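**Plan**

Numbering: C1 (bridgehead, OMe), C2 (C=O), C3 (CHOMe), C4 (CH2), C5 (bridgehead, allyl), C6 (CHMe), C7 (CHAr), C8 (CHOAc bridge). The enabling feature is the acyloin unit O–C1–C2(=O) inside the six-membered ring C1–C2–C3–C4–C5–C8, whose fully substituted carbinol carbon C1 is also a member of the cyclopentane C1–C7–C6–C5–C8.
Retrosynthesis: remove the acetyl and O-methyl groups, cut C1–C2 (acyl-anion addition of a C2 aldehyde to a C1 cyclopentanone), then C2–CH2OH (glycol cleavage), C3–OMe (epoxide opening), C5–C4 and C6–CH3 (cuprate addition/allylic alkylation), C5–allyl (Stille) and C7–aryl (rhodium-catalysed arylation).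
Forward: the cyclopentane is there from the start; aryl, allyl, methyl and the four-carbon chain are attached in that order, the ketone is moved from C8 to C1, the chain is trimmed to the α-methoxy aldehyde, and the six-membered ring is closed in step 16.
Stereochemistry: C7 from the silyloxy centre of the (S)-enone (anti arylation, then elimination); C6 and C5 by anti cuprate addition and anti alkylation; C8 by hydroxyl-directed hydride delivery; C3 by Sharpless epoxidation with D-(−)-diethyl tartrate followed by SN2 methanolysis; C1 by the geometry of the bridge.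
The C8 oxygen travels as a tert-butyldimethylsilyl ether: its oxygen is a poor nucleophile towards the activated epoxide of step 13 and it neither migrates nor leaves under the carbene conditions.

Key step: step 16

Step 1
Reactants: 1 (S)-4-[(tert-butyldimethylsilyl)oxy]cyclopent-2-en-1-one; 2 (3,4-dimethoxyphenyl)boronic acid
Product: 4 (S)-4-(3,4-dimethoxyphenyl)cyclopent-2-en-1-one, via trans-3-aryl-4-silyloxycyclopentanone 3 (not isolated)
Conditions: [Rh(OH)(cod)]2 (2.5 mol%), dioxane/H2O 10:1, 25 °C; then DBU, CH2Cl2, −20 → 0 °C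
Reagents that add atoms: none
Why: Rhodium-catalysed conjugate arylation (Hayashi–Miyaura type) should deliver the aryl group anti to the silyloxy group, and E1cB loss of silanolate then shifts the enone so that the aryl carbon (C7 of the target) keeps the configuration set by the (S)-silyloxy centre; the elimination is kept cold and short because this centre is benzylic and γ to the carbonyl.

Step 2
Reactants: 4 (S)-4-(3,4-dimethoxyphenyl)cyclopent-2-en-1-one
Product: 5 (S)-4-(3,4-dimethoxyphenyl)-2-iodocyclopent-2-en-1-one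
Conditions: I2, pyridine, CH2Cl2, 0 → 25 °C
Reagents that add atoms: iodine (II)
Why: Pyridine-mediated α-iodination of an enone (conjugate addition of pyridine, iodination of the enolate, elimination) is standard for cyclopentenones and should not touch the γ stereocentre.

Step 3
Reactants: 5 (S)-4-(3,4-dimethoxyphenyl)-2-iodocyclopent-2-en-1-one; 6 allyltributylstannane
Product: 7 (S)-2-allyl-4-(3,4-dimethoxyphenyl)cyclopent-2-en-1-one
Conditions: Pd2(dba)3 (2.5 mol%), AsPh3 (10 mol%), CuI (10 mol%), NMP, 25 °C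
Reagents that add atoms: none
Why: Stille coupling of an α-iodoenone with an allylstannane runs at room temperature with the AsPh3/CuI-accelerated zerovalent palladium catalyst, mild enough to leave the base-sensitive C7 centre alone.

Step 4
Reactants: 8 methyl (E)-4-bromobut-2-enoate
Product: 9 (E)-4-bromobut-2-en-1-ol
Conditions: iBu2AlH (2.2 equiv), CH2Cl2, −78 °C
Reagents that add atoms: none
Why: Low-temperature 1,2-reduction of the enoate gives the allylic alcohol without touching the allylic bromide or the E-alkene.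

Step 5
Reactants: 9 (E)-4-bromobut-2-en-1-ol
Product: 10 (E)-[(4-bromobut-2-en-1-yl)oxy](tert-butyl)dimethylsilane
Conditions: TBSCl, imidazole, CH2Cl2, 0 °C
Reagents that add atoms: tert-butyldimethylsilyl chloride (CC(C)(C)[Si](C)(C)Cl)
Why: Routine silylation of a primary alcohol.

Step 6
Reactants: 7 (S)-2-allyl-4-(3,4-dimethoxyphenyl)cyclopent-2-en-1-one; 10 (E)-[(4-bromobut-2-en-1-yl)oxy](tert-butyl)dimethylsilane
Product: 12 (2S,3R,4S)-2-allyl-2-[(E)-4-[(tert-butyldimethylsilyl)oxy]but-2-en-1-yl]-4-(3,4-dimethoxyphenyl)-3-methylcyclopentan-1-one, via lithium enolate 11 (not isolated)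
Conditions: Me2CuLi (from MeLi and CuI), Et2O, −78 → −30 °C; then 10, HMPA/THF, −78 → 0 °C
Reagents that add atoms: lithium dimethylcuprate ([Li+].C[Cu-]C)
Why: Tandem cuprate conjugate addition and enolate alkylation: methyl should enter C6 anti to the adjacent C7 aryl group, and the regiodefined enolate should then be alkylated at C5 by the allylic bromide anti to the new C6 methyl group, which fixes the quaternary centre with allyl cis and the C4 chain trans to methyl.

Step 7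
Reactants: 12 (2S,3R,4S)-2-allyl-2-[(E)-4-[(tert-butyldimethylsilyl)oxy]but-2-en-1-yl]-4-(3,4-dimethoxyphenyl)-3-methylcyclopentan-1-one
Product: 13 (2S,3R,4S,5S)-2-allyl-2-[(E)-4-[(tert-butyldimethylsilyl)oxy]but-2-en-1-yl]-4-(3,4-dimethoxyphenyl)-5-hydroxy-3-methylcyclopentan-1-one
Conditions: KN(SiMe3)2, THF, −78 °C; then 3-phenyl-2-(phenylsulfonyl)oxaziridine, −78 °C; NH4Cl (aq)
Reagents that add atoms: 3-phenyl-2-(phenylsulfonyl)oxaziridine (O=S(=O)(c1ccccc1)N1OC1c1ccccc1)
Why: The ketone can enolise only towards C1 because C5 is quaternary, and the potassium enolate should be hydroxylated by the Davis oxaziridine on the face anti to the C7 aryl group, giving the C1 alcohol trans to aryl.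

Step 8
Reactants: 13 (2S,3R,4S,5S)-2-allyl-2-[(E)-4-[(tert-butyldimethylsilyl)oxy]but-2-en-1-yl]-4-(3,4-dimethoxyphenyl)-5-hydroxy-3-methylcyclopentan-1-one
Product: 14 (1S,2S,3S,4R,5S)-3-allyl-3-[(E)-4-[(tert-butyldimethylsilyl)oxy]but-2-en-1-yl]-5-(3,4-dimethoxyphenyl)-4-methylcyclopentane-1,2-diol
Conditions: Me4NBH(OAc)3, MeCN/AcOH 1:1, −30 → 0 °C
Reagents that add atoms: none
Why: Hydroxyl-directed (Saksena–Evans) reduction: the C1 hydroxyl binds boron and hydride is delivered to the same face of the C8 carbonyl, so the new C8 hydroxyl should be trans to the C1 hydroxyl and cis to the C4 chain.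

Step 9
Reactants: 14 (1S,2S,3S,4R,5S)-3-allyl-3-[(E)-4-[(tert-butyldimethylsilyl)oxy]but-2-en-1-yl]-5-(3,4-dimethoxyphenyl)-4-methylcyclopentane-1,2-diol
Product: 15 (1S,2S,3R,4S,5S)-2-allyl-2-[(E)-4-[(tert-butyldimethylsilyl)oxy]but-2-en-1-yl]-4-(3,4-dimethoxyphenyl)-3-methyl-5-[(triethylsilyl)oxy]cyclopentan-1-ol
Conditions: TESCl (1.05 equiv), imidazole, CH2Cl2, −20 °C
Reagents that add atoms: triethylsilyl chloride (CC[Si](Cl)(CC)CC)
Why: The C1 hydroxyl, flanked by two CH groups, should be silylated selectively over the C8 hydroxyl, which is neopentylic next to the quaternary C5.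

Step 10
Reactants: 15 (1S,2S,3R,4S,5S)-2-allyl-2-[(E)-4-[(tert-butyldimethylsilyl)oxy]but-2-en-1-yl]-4-(3,4-dimethoxyphenyl)-3-methyl-5-[(triethylsilyl)oxy]cyclopentan-1-ol
Product: 16 tert-butyl{[(1S,2S,3R,4S,5S)-2-allyl-2-[(E)-4-[(tert-butyldimethylsilyl)oxy]but-2-en-1-yl]-4-(3,4-dimethoxyphenyl)-3-methyl-5-[(triethylsilyl)oxy]cyclopentyl]oxy}dimethylsilane
Conditions: TBSOTf, 2,6-lutidine, CH2Cl2, 0 → 25 °C
Reagents that add atoms: tert-butyldimethylsilyl triflate (CC(C)(C)[Si](C)(C)OS(=O)(=O)C(F)(F)F)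
Why: The silyl triflate silylates the hindered C8 hydroxyl, and a silyl ether is chosen because its oxygen should stay out of the epoxide opening of step 13 and is inert to the carbene conditions of step 16.

Step 11
Reactants: 16 tert-butyl{[(1S,2S,3R,4S,5S)-2-allyl-2-[(E)-4-[(tert-butyldimethylsilyl)oxy]but-2-en-1-yl]-4-(3,4-dimethoxyphenyl)-3-methyl-5-[(triethylsilyl)oxy]cyclopentyl]oxy}dimethylsilane
Product: 17 (1S,2S,3S,4R,5S)-3-allyl-2-[(tert-butyldimethylsilyl)oxy]-5-(3,4-dimethoxyphenyl)-3-[(E)-4-hydroxybut-2-en-1-yl]-4-methylcyclopentan-1-ol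
Conditions: HF·pyridine, pyridine, THF, 0 °C
Reagents that add atoms: none
Why: Buffered HF·pyridine should remove the secondary triethylsilyl and the primary tert-butyldimethylsilyl ethers well before the hindered secondary silyl ether at C8.

Step 12
Reactants: 17 (1S,2S,3S,4R,5S)-3-allyl-2-[(tert-butyldimethylsilyl)oxy]-5-(3,4-dimethoxyphenyl)-3-[(E)-4-hydroxybut-2-en-1-yl]-4-methylcyclopentan-1-ol
Product: 18 (1S,2S,3S,4R,5S)-3-allyl-2-[(tert-butyldimethylsilyl)oxy]-5-(3,4-dimethoxyphenyl)-3-{[(2R,3R)-3-(hydroxymethyl)oxiran-2-yl]methyl}-4-methylcyclopentan-1-ol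
Conditions: Ti(OiPr)4 (20 mol%), D-(−)-diethyl tartrate (24 mol%), tBuOOH, 4 Å molecular sieves, CH2Cl2, −20 °C
Reagents that add atoms: tert-butyl hydroperoxide (CC(C)(C)OO)
Why: Sharpless asymmetric epoxidation: only the allylic alcohol alkene reacts, and D-(−)-diethyl tartrate should give the (2R,3R)-epoxide under reagent control, the remote ring stereocentres having little say.

Step 13
Reactants: 18 (1S,2S,3S,4R,5S)-3-allyl-2-[(tert-butyldimethylsilyl)oxy]-5-(3,4-dimethoxyphenyl)-3-{[(2R,3R)-3-(hydroxymethyl)oxiran-2-yl]methyl}-4-methylcyclopentan-1-ol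
Product: 19 (1S,2S,3S,4R,5S)-3-allyl-2-[(tert-butyldimethylsilyl)oxy]-3-[(2S,3R)-3,4-dihydroxy-2-methoxybutyl]-5-(3,4-dimethoxyphenyl)-4-methylcyclopentan-1-ol
Conditions: Eu(OTf)3 (10 mol%), 2,6-di-tert-butyl-4-methylpyridine (20 mol%), MeOH, 25 °C
Reagents that add atoms: methanol (CO)
Why: Hydroxyl-directed Lewis acid catalysis (chelation of the epoxy alcohol to the lanthanide) should send methanol to C3 in an SN2 opening with inversion, giving the (S)-methoxy centre C3 of the target and a terminal 1,2-diol as a masked aldehyde.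

Step 14
Reactants: 19 (1S,2S,3S,4R,5S)-3-allyl-2-[(tert-butyldimethylsilyl)oxy]-3-[(2S,3R)-3,4-dihydroxy-2-methoxybutyl]-5-(3,4-dimethoxyphenyl)-4-methylcyclopentan-1-ol
Product: 20 (S)-3-[(1S,2R,3S,4S,5S)-1-allyl-5-[(tert-butyldimethylsilyl)oxy]-3-(3,4-dimethoxyphenyl)-4-hydroxy-2-methylcyclopentyl]-2-methoxypropanal
Conditions: NaIO4, THF/pH 7 buffer, 0 → 25 °C
Reagents that add atoms: none
Why: Periodate glycol cleavage of the terminal 1,2-diol unmasks the C2 aldehyde under near-neutral conditions that should leave the α-methoxy centre C3 and the isolated C1 alcohol untouched.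

Step 15
Reactants: 20 (S)-3-[(1S,2R,3S,4S,5S)-1-allyl-5-[(tert-butyldimethylsilyl)oxy]-3-(3,4-dimethoxyphenyl)-4-hydroxy-2-methylcyclopentyl]-2-methoxypropanal
Product: 21 (S)-3-[(1S,2R,3S,5S)-1-allyl-5-[(tert-butyldimethylsilyl)oxy]-3-(3,4-dimethoxyphenyl)-2-methyl-4-oxocyclopentyl]-2-methoxypropanal
Conditions: Dess–Martin periodinane, NaHCO3, CH2Cl2, 0 → 25 °C
Reagents that add atoms: none
Why: Dess–Martin oxidation converts the C1 alcohol into the ketone without over-oxidising the aldehyde, the bicarbonate buffer limiting epimerisation at C3, C7 and C8.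

Step 16
Reactants: 21 (S)-3-[(1S,2R,3S,5S)-1-allyl-5-[(tert-butyldimethylsilyl)oxy]-3-(3,4-dimethoxyphenyl)-2-methyl-4-oxocyclopentyl]-2-methoxypropanal
Product: 22 (1S,3S,5S,6R,7S,8S)-5-allyl-8-[(tert-butyldimethylsilyl)oxy]-7-(3,4-dimethoxyphenyl)-1-hydroxy-3-methoxy-6-methylbicyclo[3.2.1]octan-2-one
Conditions: 2-mesityl-6,7-dihydro-5H-pyrrolo[2,1-c][1,2,4]triazol-2-ium chloride (20 mol%), Et3N (20 mol%), CH2Cl2, 25 → 40 °C
Reagents that add atoms: none
Why: The triazolylidene released by Et3N adds to the aldehyde carbon C2, proton transfer gives the hydroxy-enamine (acyl-anion equivalent), this carbon attacks the C1 carbonyl, and the alkoxide–azolium adduct collapses to the ketol with release of the carbene. The closest known reaction type is the carbene-catalysed intramolecular crossed aldehyde–ketone benzoin reaction, which is documented for α-alkoxy aldehydes of sugar-derived keto aldehydes. The six-membered ring C1–C2–C3–C4–C5–C8 closes in a 6-exo-trig mode onto the cyclopentanone carbonyl. The new stereocentre C1 is dictated by the tether: the chain on C5 can reach the 1,3-related C1 only from its own face of the cyclopentane, so the hydroxyl must end up on the opposite face. Cross-selectivity is built in, since only the aldehyde can form the acyl-anion equivalent and only the ketone is left as acceptor, and the methoxy group at C3 is a poor leaving group, so ring closure should win over β-elimination from the hydroxy-enamine. C3, C7 and C8 must survive: a weak amine base in catalytic amount limits enolisation, C7 already sits in its preferred aryl-trans-to-methyl arrangement, and the silyl ether at C8 neither migrates nor leaves.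

Step 17
Reactants: 22 (1S,3S,5S,6R,7S,8S)-5-allyl-8-[(tert-butyldimethylsilyl)oxy]-7-(3,4-dimethoxyphenyl)-1-hydroxy-3-methoxy-6-methylbicyclo[3.2.1]octan-2-one
Product: 23 (1S,3S,5S,6R,7S,8S)-5-allyl-8-[(tert-butyldimethylsilyl)oxy]-7-(3,4-dimethoxyphenyl)-1,3-dimethoxy-6-methylbicyclo[3.2.1]octan-2-one
Conditions: MeOTf, 2,6-di-tert-butyl-4-methylpyridine, CH2Cl2, 25 → 40 °C
Reagents that add atoms: methyl triflate (COS(=O)(=O)C(F)(F)F)
Why: Methyl triflate with a hindered, non-nucleophilic pyridine methylates the tertiary bridgehead alcohol without forming an alkoxide, which avoids retro-benzoin cleavage, ketol shift and enolisation at C3.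

Step 18
Reactants: 23 (1S,3S,5S,6R,7S,8S)-5-allyl-8-[(tert-butyldimethylsilyl)oxy]-7-(3,4-dimethoxyphenyl)-1,3-dimethoxy-6-methylbicyclo[3.2.1]octan-2-one
Product: 24 (1S,3S,5S,6R,7S,8S)-5-allyl-7-(3,4-dimethoxyphenyl)-8-hydroxy-1,3-dimethoxy-6-methylbicyclo[3.2.1]octan-2-one
Conditions: HF·pyridine, THF, 0 → 40 °C
Reagents that add atoms: none
Why: Fluoride cleaves the silyl ether under mildly acidic conditions that should not enolise the C2 ketone towards C3.

Step 19
Reactants: 24 (1S,3S,5S,6R,7S,8S)-5-allyl-7-(3,4-dimethoxyphenyl)-8-hydroxy-1,3-dimethoxy-6-methylbicyclo[3.2.1]octan-2-one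
Product: 25 (1S,3S,5S,6R,7S,8S)-5-allyl-7-(3,4-dimethoxyphenyl)-1,3-dimethoxy-6-methyl-2-oxobicyclo[3.2.1]octan-8-yl acetate
Conditions: Ac2O, DMAP (cat.), pyridine, CH2Cl2, 25 °C
Reagents that add atoms: acetic anhydride (CC(=O)OC(C)=O)
Why: DMAP-catalysed acetylation of the hindered secondary C8 alcohol completes the target without basic conditions strong enough to epimerise C3.

**Compound list**

1 | (S)-4-[(tert-butyldimethylsilyl)oxy]cyclopent-2-en-1-one | O=C1C=C[C@@H](O[Si](C)(C)C(C)(C)C)C1 | starting material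
2 | (3,4-dimethoxyphenyl)boronic acid | COc1ccc(B(O)O)cc1OC | starting material
3 | (3R,4S)-4-[(tert-butyldimethylsilyl)oxy]-3-(3,4-dimethoxyphenyl)cyclopentan-1-one (aryl trans to silyloxy) | O=C1C[C@H](c2ccc(OC)c(OC)c2)[C@@H](O[Si](C)(C)C(C)(C)C)C1 | intermediate (not isolated)
4 | (S)-4-(3,4-dimethoxyphenyl)cyclopent-2-en-1-one | O=C1C=C[C@@H](c2ccc(OC)c(OC)c2)C1 | intermediate
5 | (S)-4-(3,4-dimethoxyphenyl)-2-iodocyclopent-2-en-1-one | O=C1C(I)=C[C@@H](c2ccc(OC)c(OC)c2)C1 | intermediate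
6 | allyltributylstannane | C=CC[Sn](CCCC)(CCCC)CCCC | starting material
7 | (S)-2-allyl-4-(3,4-dimethoxyphenyl)cyclopent-2-en-1-one | C=CCC1=C[C@@H](c2ccc(OC)c(OC)c2)CC1=O | intermediate
8 | methyl (E)-4-bromobut-2-enoate | COC(=O)/C=C/CBr | starting material
9 | (E)-4-bromobut-2-en-1-ol | OC/C=C/CBr | intermediate
10 | (E)-[(4-bromobut-2-en-1-yl)oxy](tert-butyl)dimethylsilane | CC(C)(C)[Si](C)(C)OC/C=C/CBr | intermediate
11 | lithium (3R,4S)-2-allyl-4-(3,4-dimethoxyphenyl)-3-methylcyclopent-1-en-1-olate (methyl trans to aryl) | C=CCC1=C(O[Li])C[C@H](c2ccc(OC)c(OC)c2)[C@H]1C | intermediate (not isolated)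
12 | (2S,3R,4S)-2-allyl-2-[(E)-4-[(tert-butyldimethylsilyl)oxy]but-2-en-1-yl]-4-(3,4-dimethoxyphenyl)-3-methylcyclopentan-1-one | C=CC[C@]1(C/C=C/CO[Si](C)(C)C(C)(C)C)[C@H](C)[C@@H](c2ccc(OC)c(OC)c2)CC1=O | intermediate
13 | (2S,3R,4S,5S)-2-allyl-2-[(E)-4-[(tert-butyldimethylsilyl)oxy]but-2-en-1-yl]-4-(3,4-dimethoxyphenyl)-5-hydroxy-3-methylcyclopentan-1-one | C=CC[C@]1(C/C=C/CO[Si](C)(C)C(C)(C)C)[C@H](C)[C@@H](c2ccc(OC)c(OC)c2)[C@H](O)C1=O | intermediate
14 | (1S,2S,3S,4R,5S)-3-allyl-3-[(E)-4-[(tert-butyldimethylsilyl)oxy]but-2-en-1-yl]-5-(3,4-dimethoxyphenyl)-4-methylcyclopentane-1,2-diol (trans-diol) | C=CC[C@]1(C/C=C/CO[Si](C)(C)C(C)(C)C)[C@H](C)[C@@H](c2ccc(OC)c(OC)c2)[C@H](O)[C@H]1O | intermediate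
15 | (1S,2S,3R,4S,5S)-2-allyl-2-[(E)-4-[(tert-butyldimethylsilyl)oxy]but-2-en-1-yl]-4-(3,4-dimethoxyphenyl)-3-methyl-5-[(triethylsilyl)oxy]cyclopentan-1-ol | C=CC[C@]1(C/C=C/CO[Si](C)(C)C(C)(C)C)[C@H](C)[C@@H](c2ccc(OC)c(OC)c2)[C@H](O[Si](CC)(CC)CC)[C@H]1O | intermediate
16 | tert-butyl{[(1S,2S,3R,4S,5S)-2-allyl-2-[(E)-4-[(tert-butyldimethylsilyl)oxy]but-2-en-1-yl]-4-(3,4-dimethoxyphenyl)-3-methyl-5-[(triethylsilyl)oxy]cyclopentyl]oxy}dimethylsilane | C=CC[C@]1(C/C=C/CO[Si](C)(C)C(C)(C)C)[C@H](C)[C@@H](c2ccc(OC)c(OC)c2)[C@H](O[Si](CC)(CC)CC)[C@H]1O[Si](C)(C)C(C)(C)C | intermediate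
17 | (1S,2S,3S,4R,5S)-3-allyl-2-[(tert-butyldimethylsilyl)oxy]-5-(3,4-dimethoxyphenyl)-3-[(E)-4-hydroxybut-2-en-1-yl]-4-methylcyclopentan-1-ol | C=CC[C@]1(C/C=C/CO)[C@H](C)[C@@H](c2ccc(OC)c(OC)c2)[C@H](O)[C@H]1O[Si](C)(C)C(C)(C)C | intermediate
18 | (1S,2S,3S,4R,5S)-3-allyl-2-[(tert-butyldimethylsilyl)oxy]-5-(3,4-dimethoxyphenyl)-3-{[(2R,3R)-3-(hydroxymethyl)oxiran-2-yl]methyl}-4-methylcyclopentan-1-ol | C=CC[C@]1(C[C@H]2O[C@@H]2CO)[C@H](C)[C@@H](c3ccc(OC)c(OC)c3)[C@H](O)[C@H]1O[Si](C)(C)C(C)(C)C | intermediate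
19 | (1S,2S,3S,4R,5S)-3-allyl-2-[(tert-butyldimethylsilyl)oxy]-3-[(2S,3R)-3,4-dihydroxy-2-methoxybutyl]-5-(3,4-dimethoxyphenyl)-4-methylcyclopentan-1-ol | C=CC[C@]1(C[C@H](OC)[C@H](O)CO)[C@H](C)[C@@H](c2ccc(OC)c(OC)c2)[C@H](O)[C@H]1O[Si](C)(C)C(C)(C)C | intermediate
20 | (S)-3-[(1S,2R,3S,4S,5S)-1-allyl-5-[(tert-butyldimethylsilyl)oxy]-3-(3,4-dimethoxyphenyl)-4-hydroxy-2-methylcyclopentyl]-2-methoxypropanal | C=CC[C@]1(C[C@H](OC)C=O)[C@H](C)[C@@H](c2ccc(OC)c(OC)c2)[C@H](O)[C@H]1O[Si](C)(C)C(C)(C)C | intermediate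
21 | (S)-3-[(1S,2R,3S,5S)-1-allyl-5-[(tert-butyldimethylsilyl)oxy]-3-(3,4-dimethoxyphenyl)-2-methyl-4-oxocyclopentyl]-2-methoxypropanal | C=CC[C@]1(C[C@H](OC)C=O)[C@H](C)[C@@H](c2ccc(OC)c(OC)c2)C(=O)[C@H]1O[Si](C)(C)C(C)(C)C | intermediate
22 | (1S,3S,5S,6R,7S,8S)-5-allyl-8-[(tert-butyldimethylsilyl)oxy]-7-(3,4-dimethoxyphenyl)-1-hydroxy-3-methoxy-6-methylbicyclo[3.2.1]octan-2-one | C=CC[C@]12C[C@H](OC)C(=O)[C@](O)([C@H](c3ccc(OC)c(OC)c3)[C@H]1C)[C@H]2O[Si](C)(C)C(C)(C)C | intermediate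
23 | (1S,3S,5S,6R,7S,8S)-5-allyl-8-[(tert-butyldimethylsilyl)oxy]-7-(3,4-dimethoxyphenyl)-1,3-dimethoxy-6-methylbicyclo[3.2.1]octan-2-one | C=CC[C@]12C[C@H](OC)C(=O)[C@](OC)([C@H](c3ccc(OC)c(OC)c3)[C@H]1C)[C@H]2O[Si](C)(C)C(C)(C)C | intermediate
24 | (1S,3S,5S,6R,7S,8S)-5-allyl-7-(3,4-dimethoxyphenyl)-8-hydroxy-1,3-dimethoxy-6-methylbicyclo[3.2.1]octan-2-one | C=CC[C@]12C[C@H](OC)C(=O)[C@](OC)([C@H](c3ccc(OC)c(OC)c3)[C@H]1C)[C@H]2O | intermediate
25 | (1S,3S,5S,6R,7S,8S)-5-allyl-7-(3,4-dimethoxyphenyl)-1,3-dimethoxy-6-methyl-2-oxobicyclo[3.2.1]octan-8-yl acetate | C=CC[C@]12C[C@H](OC)C(=O)[C@](OC)([C@H](c3ccc(OC)c(OC)c3)[C@H]1C)[C@H]2OC(C)=O | target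

**Count and risks**

Total step count: 19. Longest linear sequence: 17 steps (steps 1–3 and 6–19, from compound 1); steps 4–5 make the side-chain bromide 10.

Steps most likely to fail:

1. Step 16. The attacked face of the C1 carbonyl is flanked by the C7 aryl and the C8 silyloxy groups, so ring closure may be slow enough for amine-mediated epimerisation at C3 or aldol pathways through the ketone enol to compete. Fallback: from 21, a samarium diiodide ketyl–carbonyl (pinacol-type) cyclisation (SmI2, tBuOH, THF, −78 °C) would form the same C1–C2 bond and the same ring, giving 5-allyl-8-[(tert-butyldimethylsilyl)oxy]-7-(3,4-dimethoxyphenyl)-3-methoxy-6-methylbicyclo[3.2.1]octane-1,2-diol F1 (configured as 22 at every carbon other than C2). Oxidation of its secondary C2 carbinol with IBX in DMSO would return to the route at 22.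

2. Step 13. Regiocontrol of the epoxide opening may be lost (attack at C2, or epoxide migration before opening). Fallback: from 18, regiocontrol would be enforced electronically by a temporary ester.
   - The primary alcohol would be oxidised with TEMPO/PhI(OAc)2 in MeCN/H2O to (2S,3R)-3-{[(1S,2R,3S,4S,5S)-1-allyl-5-[(tert-butyldimethylsilyl)oxy]-3-(3,4-dimethoxyphenyl)-4-hydroxy-2-methylcyclopentyl]methyl}oxirane-2-carboxylic acid F2.
   - Esterification with Me3SiCHN2 would give its methyl ester F3.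
   - Acid-catalysed methanolysis (camphorsulfonic acid, MeOH) should open the glycidic ester at the carbon remote from the ester, with inversion, to methyl (2S,3S)-4-[(1S,2R,3S,4S,5S)-1-allyl-5-[(tert-butyldimethylsilyl)oxy]-3-(3,4-dimethoxyphenyl)-4-hydroxy-2-methylcyclopentyl]-2-hydroxy-3-methoxybutanoate F4.
   - Reduction with LiBH4 would rejoin the route at 19.

3. Step 6. C-alkylation of the hindered, tetrasubstituted enolate may be sluggish (proton transfer from C1, O-alkylation) and facial selectivity at C5 may erode. Fallback: from 7, Me2CuLi addition in the presence of Me3SiCl would give the isolable {[(3R,4S)-2-allyl-4-(3,4-dimethoxyphenyl)-3-methylcyclopent-1-en-1-yl]oxy}trimethylsilane F5. A Tsuji–Trost allylic alkylation with 2-vinyloxirane and Pd(PPh3)4 in THF (outer-sphere attack of the liberated enolate on the π-allylpalladium alkoxide, again anti to the C6 methyl) would give (2S,3R,4S)-2-allyl-4-(3,4-dimethoxyphenyl)-2-[(E)-4-hydroxybut-2-en-1-yl]-3-methylcyclopentan-1-one F6. Silylation with TBSCl/imidazole would return to the route at 12.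

Further compounds
F1 | step 16 | 5-allyl-8-[(tert-butyldimethylsilyl)oxy]-7-(3,4-dimethoxyphenyl)-3-methoxy-6-methylbicyclo[3.2.1]octane-1,2-diol (C2 carbinol either way) | C=CC[C@]12C[C@H](OC)C(O)[C@](O)([C@H](c3ccc(OC)c(OC)c3)[C@H]1C)[C@H]2O[Si](C)(C)C(C)(C)C
F2 | step 13 | (2S,3R)-3-{[(1S,2R,3S,4S,5S)-1-allyl-5-[(tert-butyldimethylsilyl)oxy]-3-(3,4-dimethoxyphenyl)-4-hydroxy-2-methylcyclopentyl]methyl}oxirane-2-carboxylic acid | C=CC[C@]1(C[C@H]2O[C@@H]2C(=O)O)[C@H](C)[C@@H](c3ccc(OC)c(OC)c3)[C@H](O)[C@H]1O[Si](C)(C)C(C)(C)C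
F3 | step 13 | methyl (2S,3R)-3-{[(1S,2R,3S,4S,5S)-1-allyl-5-[(tert-butyldimethylsilyl)oxy]-3-(3,4-dimethoxyphenyl)-4-hydroxy-2-methylcyclopentyl]methyl}oxirane-2-carboxylate | C=CC[C@]1(C[C@H]2O[C@@H]2C(=O)OC)[C@H](C)[C@@H](c3ccc(OC)c(OC)c3)[C@H](O)[C@H]1O[Si](C)(C)C(C)(C)C
F4 | step 13 | methyl (2S,3S)-4-[(1S,2R,3S,4S,5S)-1-allyl-5-[(tert-butyldimethylsilyl)oxy]-3-(3,4-dimethoxyphenyl)-4-hydroxy-2-methylcyclopentyl]-2-hydroxy-3-methoxybutanoate | C=CC[C@]1(C[C@H](OC)[C@H](O)C(=O)OC)[C@H](C)[C@@H](c2ccc(OC)c(OC)c2)[C@H](O)[C@H]1O[Si](C)(C)C(C)(C)C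
F5 | step 6 | {[(3R,4S)-2-allyl-4-(3,4-dimethoxyphenyl)-3-methylcyclopent-1-en-1-yl]oxy}trimethylsilane | C=CCC1=C(O[Si](C)(C)C)C[C@H](c2ccc(OC)c(OC)c2)[C@H]1C
F6 | step 6 | (2S,3R,4S)-2-allyl-4-(3,4-dimethoxyphenyl)-2-[(E)-4-hydroxybut-2-en-1-yl]-3-methylcyclopentan-1-one | C=CC[C@]1(C/C=C/CO)[C@H](C)[C@@H](c2ccc(OC)c(OC)c2)CC1=O
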